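**Retrosynthetic overview**

1. Target 38 ⇐ triene-enal 37 by ring-closing metathesis at C4=C5; the ten-membered carbocycle is formed last, with the new trisubstituted alkene cis within the ring.
2. 37 ⇐ aldehyde 31 + (R)-bromomethyl butenolide 13 by Zn-Barbier allylation (C7–C8 bond; C6 controls C7 and C8), then C8 acylation with (S)-2-methylbutanoic acid and C14 desilylation/oxidation.
3. 13 ⇐ (R)-enynol 6 (propargyl alcohol + acrolein, kinetic resolution) by trans-hydroalumination/iodination, lithiation–carboxylation–lactonisation and Appel bromination.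
4. 31 ⇐ aldehyde 19 (Johnson–Claisen on 2-methylidenepropane-1,3-diol) + phosphonate 23 by E-selective Horner–Wadsworth–Emmons olefination, then protecting-group adjustment.
5. Ring order: butenolide (later the α-methylene-γ-lactone) first, ten-membered ring second.

Assumption: germacrane numbering is used (lactone C12–O–C6, exocyclic methylene C13, formyl C14, acetoxymethyl C15); the SMILES is read as 6R,7R,8S with an (S)-2-methylbutanoate and both ring alkenes cis within the ring (each E by CIP).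

**Fragment 1 (compound 13)**

Step 1
Reactants: 1 prop-2-yn-1-ol
Product: 2 tert-butyldimethyl(prop-2-yn-1-yloxy)silane
Conditions: TBSCl, imidazole, CH2Cl2, 0 °C → rt
Reagents that add atoms: tert-butyldimethylsilyl chloride, CC(C)(C)[Si](C)(C)Cl
Why: Standard O-silylation (silyl ether formation) masks the future C13 hydroxyl through the organometallic steps.

Step 2
Reactants: 2 tert-butyldimethyl(prop-2-yn-1-yloxy)silane, 3 acrolein
Product: 5 rac-6-[(tert-butyldimethylsilyl)oxy]hex-1-en-4-yn-3-ol, via lithium acetylide 4 (not isolated)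
Conditions: n-BuLi, THF, −78 °C; then 3, −78 °C; aq NH4Cl
Reagents that add atoms: none
Why: 1,2-Addition of a lithium acetylide to the enal carbonyl (acetylide addition) forms the C6–C7 bond; the carbinol is racemic at this stage.

Step 3
Reactants: 5 rac-6-[(tert-butyldimethylsilyl)oxy]hex-1-en-4-yn-3-ol
Product: 6 (3R)-6-[(tert-butyldimethylsilyl)oxy]hex-1-en-4-yn-3-ol
Conditions: Ti(OiPr)4 (0.15 equiv), D-(−)-diisopropyl tartrate (0.2 equiv), t-BuOOH (0.6 equiv), 4 Å molecular sieves, CH2Cl2, −20 °C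
Reagents that add atoms: none
Why: Sharpless kinetic resolution: with the D-(−)-tartrate the S enantiomer of this vinyl carbinol is epoxidised much faster and is removed as its erythro epoxy alcohol, leaving the 3R alcohol (future C6) in high ee at about 55% conversion.

Step 4
Reactants: 6 (3R)-6-[(tert-butyldimethylsilyl)oxy]hex-1-en-4-yn-3-ol
Product: 8 (3R,4Z)-6-[(tert-butyldimethylsilyl)oxy]-5-iodohexa-1,4-dien-3-ol, via cyclic vinylalanate 7 (not isolated)
Conditions: NaAlH2(OCH2CH2OMe)2, THF, 0 °C; EtOAc; then I2, −78 → 0 °C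
Reagents that add atoms: iodine, II
Why: Hydroxyl-directed trans-hydroalumination puts H on the proximal alkyne carbon (C7) and aluminium on the distal one (C11) cis to the carbinol, and iodinolysis with retention gives the Z vinyl iodide.

Step 5
Reactants: 8 (3R,4Z)-6-[(tert-butyldimethylsilyl)oxy]-5-iodohexa-1,4-dien-3-ol
Product: 11 (5R)-3-{[(tert-butyldimethylsilyl)oxy]methyl}-5-ethenylfuran-2(5H)-one, via dilithio species 9 (not isolated), via hydroxy acid 10 (not isolated)
Conditions: t-BuLi (3.1 equiv), Et2O, −78 °C; CO2; AcOH, −78 °C → rt; PPTS (cat.), CH2Cl2, rt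
Reagents that add atoms: carbon dioxide, O=C=O
Why: Iodine–lithium exchange with retention of alkene geometry, carboxylation (C12) and spontaneous lactonisation of the Z γ-hydroxy enoic acid give the butenolide without touching the C6 stereocentre.

Step 6
Reactants: 11 (5R)-3-{[(tert-butyldimethylsilyl)oxy]methyl}-5-ethenylfuran-2(5H)-one
Product: 12 (5R)-5-ethenyl-3-(hydroxymethyl)furan-2(5H)-one
Conditions: HF·pyridine, THF, 0 °C → rt
Reagents that add atoms: none
Why: Fluoride-mediated desilylation under non-basic conditions keeps the base-sensitive γ-position of the butenolide intact.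

Step 7
Reactants: 12 (5R)-5-ethenyl-3-(hydroxymethyl)furan-2(5H)-one
Product: 13 (5R)-3-(bromomethyl)-5-ethenylfuran-2(5H)-one
Conditions: CBr4, PPh3, CH2Cl2, 0 °C
Reagents that add atoms: carbon tetrabromide, BrC(Br)(Br)Br
Why: Appel bromination converts the primary allylic alcohol into the allylic bromide under neutral conditions.

**Fragment 2 (compound 31)**

Step 8
Reactants: 14 2-methylidenepropane-1,3-diol
Product: 15 2-{[(4-methoxybenzyl)oxy]methyl}prop-2-en-1-ol
Conditions: NaH (1.0 equiv), 14 (2 equiv), THF/DMF, 0 °C; PMBCl, Bu4NI (cat.), rt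
Reagents that add atoms: 4-methoxybenzyl chloride, COc1ccc(CCl)cc1
Why: Williamson monoetherification of the symmetrical diol (excess diol) protects the future C15 oxygen.

Step 9
Reactants: 15 2-{[(4-methoxybenzyl)oxy]methyl}prop-2-en-1-ol, 16 triethyl orthoacetate
Product: 18 ethyl 4-{[(4-methoxybenzyl)oxy]methyl}pent-4-enoate, via ketene acetal 17 (not isolated)
Conditions: EtCO2H (cat.), neat 16, 140 °C, EtOH distilled off
Reagents that add atoms: none
Why: Johnson–Claisen rearrangement forms the C2–C3 bond and transposes the alkene to the 1,1-disubstituted C4 methylidene.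

Step 10
Reactants: 18 ethyl 4-{[(4-methoxybenzyl)oxy]methyl}pent-4-enoate
Product: 19 4-{[(4-methoxybenzyl)oxy]methyl}pent-4-enal
Conditions: iBu2AlH (1.05 equiv), CH2Cl2, −78 °C; aq potassium sodium tartrate
Reagents that add atoms: none
Why: Partial reduction of the ester through the stable tetrahedral aluminium hemiacetal at −78 °C gives the C1 aldehyde.

Step 11
Reactants: 20 triethyl phosphonoacetate, 21 (2-bromoethoxy)(tert-butyl)dimethylsilane
Product: 23 ethyl 4-[(tert-butyldimethylsilyl)oxy]-2-(diethoxyphosphoryl)butanoate (racemic), via sodium phosphonate carbanion 22 (not isolated)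
Conditions: NaH, DMF, 0 °C; then 21, NaI (cat.), 60 °C
Reagents that add atoms: none
Why: C-Alkylation of the stabilised phosphonoacetate carbanion with a primary bromide (SN2) installs the C9–C8 unit.

Step 12
Reactants: 19 4-{[(4-methoxybenzyl)oxy]methyl}pent-4-enal, 23 ethyl 4-[(tert-butyldimethylsilyl)oxy]-2-(diethoxyphosphoryl)butanoate
Product: 25 ethyl (2E)-2-{2-[(tert-butyldimethylsilyl)oxy]ethyl}-6-{[(4-methoxybenzyl)oxy]methyl}hepta-2,6-dienoate, via sodium phosphonate carbanion 24 (not isolated)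
Conditions: NaH, THF, 0 °C; then 19, 0 °C → rt; minor Z isomer removed by chromatography
Reagents that add atoms: none
Why: Horner–Wadsworth–Emmons olefination gives mainly the thermodynamic E enoate (ester trans to C2), which is the C1=C10 geometry of the target (C2 cis to C9).

Step 13
Reactants: 25 ethyl (2E)-2-{2-[(tert-butyldimethylsilyl)oxy]ethyl}-6-{[(4-methoxybenzyl)oxy]methyl}hepta-2,6-dienoate
Product: 26 (2E)-2-{2-[(tert-butyldimethylsilyl)oxy]ethyl}-6-{[(4-methoxybenzyl)oxy]methyl}hepta-2,6-dien-1-ol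
Conditions: iBu2AlH (2.5 equiv), CH2Cl2, −78 → 0 °C; aq potassium sodium tartrate
Reagents that add atoms: none
Why: 1,2-Reduction of the enoate gives the C14 allylic alcohol without touching the silyl or PMB ethers.

Step 14
Reactants: 26 (2E)-2-{2-[(tert-butyldimethylsilyl)oxy]ethyl}-6-{[(4-methoxybenzyl)oxy]methyl}hepta-2,6-dien-1-ol
Product: 27 tert-butyl{[(2E)-2-{2-[(tert-butyldimethylsilyl)oxy]ethyl}-6-{[(4-methoxybenzyl)oxy]methyl}hepta-2,6-dien-1-yl]oxy}diphenylsilane
Conditions: TBDPSCl, imidazole, CH2Cl2, rt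
Reagents that add atoms: tert-butyl(chloro)diphenylsilane, CC(C)(C)[Si](Cl)(c1ccccc1)c1ccccc1
Why: Silylation gives a C14 ether that survives the later acidic TBS removal and is cleaved by fluoride at the end.

Step 15
Reactants: 27 tert-butyl{[(2E)-2-{2-[(tert-butyldimethylsilyl)oxy]ethyl}-6-{[(4-methoxybenzyl)oxy]methyl}hepta-2,6-dien-1-yl]oxy}diphenylsilane
Product: 28 (5E)-6-{[(tert-butyldiphenylsilyl)oxy]methyl}-8-[(tert-butyldimethylsilyl)oxy]-2-methylideneoct-5-en-1-ol
Conditions: DDQ, CH2Cl2/pH 7 buffer, 0 °C → rt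
Reagents that add atoms: none
Why: Oxidative PMB cleavage frees only the C15 hydroxyl, as both silyl ethers are inert to DDQ.

Step 16
Reactants: 28 (5E)-6-{[(tert-butyldiphenylsilyl)oxy]methyl}-8-[(tert-butyldimethylsilyl)oxy]-2-methylideneoct-5-en-1-ol
Product: 29 (5E)-6-{[(tert-butyldiphenylsilyl)oxy]methyl}-8-[(tert-butyldimethylsilyl)oxy]-2-methylideneoct-5-en-1-yl acetate
Conditions: Ac2O, pyridine, DMAP (cat.), CH2Cl2, 0 °C → rt
Reagents that add atoms: acetic anhydride, CC(=O)OC(C)=O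
Why: Acetylation installs the C15 acetate of the target once all hydride reductions are over.

Step 17
Reactants: 29 (5E)-6-{[(tert-butyldiphenylsilyl)oxy]methyl}-8-[(tert-butyldimethylsilyl)oxy]-2-methylideneoct-5-en-1-yl acetate
Product: 30 (5E)-6-{[(tert-butyldiphenylsilyl)oxy]methyl}-8-hydroxy-2-methylideneoct-5-en-1-yl acetate
Conditions: CSA (0.1 equiv), MeOH/CH2Cl2, 0 °C
Reagents that add atoms: none
Why: Acid-catalysed methanolysis removes the primary TBS ether far faster than the TBDPS ether, and the acetate is stable at 0 °C (selective desilylation).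

Step 18
Reactants: 30 (5E)-6-{[(tert-butyldiphenylsilyl)oxy]methyl}-8-hydroxy-2-methylideneoct-5-en-1-yl acetate
Product: 31 (5E)-6-{[(tert-butyldiphenylsilyl)oxy]methyl}-2-methylidene-8-oxooct-5-en-1-yl acetate
Conditions: Dess–Martin periodinane, NaHCO3, CH2Cl2, 0 °C; used at once
Reagents that add atoms: none
Why: Buffered Dess–Martin oxidation gives the β,γ-unsaturated C8 aldehyde without base- or acid-induced migration of the alkene into conjugation.

**Coupling and endgame**

Step 19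
Reactants: 31 (5E)-6-{[(tert-butyldiphenylsilyl)oxy]methyl}-2-methylidene-8-oxooct-5-en-1-yl acetate, 13 (5R)-3-(bromomethyl)-5-ethenylfuran-2(5H)-one
Product: 33 (5E,8S)-6-{[(tert-butyldiphenylsilyl)oxy]methyl}-8-[(2R,3R)-2-ethenyl-4-methylidene-5-oxooxolan-3-yl]-8-hydroxy-2-methylideneoct-5-en-1-yl acetate, via allylzinc bromide 32 (not isolated)
Conditions: Zn dust, THF/sat. aq NH4Cl (2:1), 0 °C → rt
Reagents that add atoms: none
Why: Barbier allylation: the ring-locked allylzinc (C6 trans to CH2Zn) adds through C7 in a Zimmerman–Traxler chair on the face anti to the C6 vinyl group, giving the 6,7-trans lactone (7R), the anti carbinol (8S) and the exocyclic C11=C13 methylidene.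

Step 20
Reactants: 33 (5E,8S)-6-{[(tert-butyldiphenylsilyl)oxy]methyl}-8-[(2R,3R)-2-ethenyl-4-methylidene-5-oxooxolan-3-yl]-8-hydroxy-2-methylideneoct-5-en-1-yl acetate, 34 (2S)-2-methylbutanoic acid
Product: 35 (1S,3E)-8-acetoxy-3-{[(tert-butyldiphenylsilyl)oxy]methyl}-1-[(2R,3R)-2-ethenyl-4-methylidene-5-oxooxolan-3-yl]-7-methylideneoct-3-en-1-yl (2S)-2-methylbutanoate
Conditions: DCC, DMAP (cat.), CH2Cl2, 0 °C → rt
Reagents that add atoms: none
Why: Steglich esterification acylates the C8 hydroxyl with retention at C8 and, at 0 °C with catalytic DMAP, without epimerising the acid α-centre.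

Step 21
Reactants: 35 (1S,3E)-8-acetoxy-3-{[(tert-butyldiphenylsilyl)oxy]methyl}-1-[(2R,3R)-2-ethenyl-4-methylidene-5-oxooxolan-3-yl]-7-methylideneoct-3-en-1-yl (2S)-2-methylbutanoate
Product: 36 (1S,3E)-8-acetoxy-1-[(2R,3R)-2-ethenyl-4-methylidene-5-oxooxolan-3-yl]-3-(hydroxymethyl)-7-methylideneoct-3-en-1-yl (2S)-2-methylbutanoate
Conditions: HF·pyridine, pyridine/THF, 0 °C → rt
Reagents that add atoms: none
Why: Buffered fluoride desilylation frees the C14 allylic alcohol while the esters and the α-methylene lactone are untouched.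

Step 22
Reactants: 36 (1S,3E)-8-acetoxy-1-[(2R,3R)-2-ethenyl-4-methylidene-5-oxooxolan-3-yl]-3-(hydroxymethyl)-7-methylideneoct-3-en-1-yl (2S)-2-methylbutanoate
Product: 37 (1S,3E)-8-acetoxy-1-[(2R,3R)-2-ethenyl-4-methylidene-5-oxooxolan-3-yl]-3-formyl-7-methylideneoct-3-en-1-yl (2S)-2-methylbutanoate
Conditions: Dess–Martin periodinane, NaHCO3, CH2Cl2, 0 °C
Reagents that add atoms: none
Why: Dess–Martin oxidation of the allylic alcohol gives the C14 enal, already in its stable E geometry, and makes the C1=C10 alkene electron-poor and inert to metathesis.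

Step 23
Reactants: 37 (1S,3E)-8-acetoxy-1-[(2R,3R)-2-ethenyl-4-methylidene-5-oxooxolan-3-yl]-3-formyl-7-methylideneoct-3-en-1-yl (2S)-2-methylbutanoate
Product: 38 [(3aR,4S,6E,10E,11aR)-10-(acetoxymethyl)-6-formyl-3-methylidene-2-oxo-2,3,3a,4,5,8,9,11a-octahydrocyclodeca[b]furan-4-yl] (2S)-2-methylbutanoate
Conditions: second-generation Grubbs catalyst RuCl2(=CHPh)(H2IMes)(PCy3) (15 mol %, in portions), toluene (1 mM), 80 °C, argon sparge
Reagents that add atoms: none
Why: Ring-closing metathesis: the ruthenium carbene formed at the C5 vinyl group closes onto the 1,1-disubstituted C4 alkene, and the ten-membered ring favours the ring-cis trisubstituted alkene (CH2OAc trans to C6); the conjugated enal and α-methylene lactone alkenes do not compete.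

**Compound list**

1 | prop-2-yn-1-ol | C#CCO | starting material
2 | tert-butyldimethyl(prop-2-yn-1-yloxy)silane | C#CCO[Si](C)(C)C(C)(C)C | intermediate
3 | acrolein (prop-2-enal) | C=CC=O | starting material
4 | {3-[(tert-butyldimethylsilyl)oxy]prop-1-yn-1-yl}lithium (lithium acetylide of 2) | [Li]C#CCO[Si](C)(C)C(C)(C)C | intermediate
5 | rac-6-[(tert-butyldimethylsilyl)oxy]hex-1-en-4-yn-3-ol | C=CC(O)C#CCO[Si](C)(C)C(C)(C)C | intermediate
6 | (3R)-6-[(tert-butyldimethylsilyl)oxy]hex-1-en-4-yn-3-ol | C=C[C@@H](O)C#CCO[Si](C)(C)C(C)(C)C | intermediate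
7 | sodium cyclic vinylalanate of 6 (five-membered C–Al–O ring, two 2-methoxyethoxy ligands on Al, 5R) | [Na+].COCCO[Al-]1(OCCOC)O[C@H](C=C)C=C1CO[Si](C)(C)C(C)(C)C | intermediate
8 | (3R,4Z)-6-[(tert-butyldimethylsilyl)oxy]-5-iodohexa-1,4-dien-3-ol | C=C[C@@H](O)/C=C(I)/CO[Si](C)(C)C(C)(C)C | intermediate
9 | dilithio species of 8 (lithium alkoxide, Z vinyllithium in place of iodide) | C=C[C@@H](O[Li])/C=C([Li])/CO[Si](C)(C)C(C)(C)C | intermediate
10 | (2Z,4R)-2-{[(tert-butyldimethylsilyl)oxy]methyl}-4-hydroxyhexa-2,5-dienoic acid | C=C[C@@H](O)/C=C(C(=O)O)/CO[Si](C)(C)C(C)(C)C | intermediate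
11 | (5R)-3-{[(tert-butyldimethylsilyl)oxy]methyl}-5-ethenylfuran-2(5H)-one | O=C1O[C@H](C=C)C=C1CO[Si](C)(C)C(C)(C)C | intermediate
12 | (5R)-5-ethenyl-3-(hydroxymethyl)furan-2(5H)-one | O=C1O[C@H](C=C)C=C1CO | intermediate
13 | (5R)-3-(bromomethyl)-5-ethenylfuran-2(5H)-one | O=C1O[C@H](C=C)C=C1CBr | intermediate
14 | 2-methylidenepropane-1,3-diol | C=C(CO)CO | starting material
15 | 2-{[(4-methoxybenzyl)oxy]methyl}prop-2-en-1-ol | C=C(CO)COCc1ccc(OC)cc1 | intermediate
16 | triethyl orthoacetate | CC(OCC)(OCC)OCC | starting material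
17 | 1-ethoxyvinyl ether of 15 (mixed ketene acetal) | C=C(OCC)OCC(=C)COCc1ccc(OC)cc1 | intermediate
18 | ethyl 4-{[(4-methoxybenzyl)oxy]methyl}pent-4-enoate | CCOC(=O)CCC(=C)COCc1ccc(OC)cc1 | intermediate
19 | 4-{[(4-methoxybenzyl)oxy]methyl}pent-4-enal | O=CCCC(=C)COCc1ccc(OC)cc1 | intermediate
20 | triethyl phosphonoacetate | CCOC(=O)CP(=O)(OCC)OCC | starting material
21 | (2-bromoethoxy)(tert-butyl)dimethylsilane | BrCCO[Si](C)(C)C(C)(C)C | starting material
22 | sodium salt of 20 (phosphonate carbanion) | [Na+].CCOC(=O)[CH-]P(=O)(OCC)OCC | intermediate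
23 | ethyl 4-[(tert-butyldimethylsilyl)oxy]-2-(diethoxyphosphoryl)butanoate (racemic) | CCOC(=O)C(CCO[Si](C)(C)C(C)(C)C)P(=O)(OCC)OCC | intermediate
24 | sodium salt of 23 (phosphonate carbanion) | [Na+].CCOC(=O)[C-](CCO[Si](C)(C)C(C)(C)C)P(=O)(OCC)OCC | intermediate
25 | ethyl (2E)-2-{2-[(tert-butyldimethylsilyl)oxy]ethyl}-6-{[(4-methoxybenzyl)oxy]methyl}hepta-2,6-dienoate | CCOC(=O)/C(CCO[Si](C)(C)C(C)(C)C)=C/CCC(=C)COCc1ccc(OC)cc1 | intermediate
26 | (2E)-2-{2-[(tert-butyldimethylsilyl)oxy]ethyl}-6-{[(4-methoxybenzyl)oxy]methyl}hepta-2,6-dien-1-ol | OC/C(CCO[Si](C)(C)C(C)(C)C)=C/CCC(=C)COCc1ccc(OC)cc1 | intermediate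
27 | tert-butyl{[(2E)-2-{2-[(tert-butyldimethylsilyl)oxy]ethyl}-6-{[(4-methoxybenzyl)oxy]methyl}hepta-2,6-dien-1-yl]oxy}diphenylsilane | CC(C)(C)[Si](c1ccccc1)(c1ccccc1)OC/C(CCO[Si](C)(C)C(C)(C)C)=C/CCC(=C)COCc1ccc(OC)cc1 | intermediate
28 | (5E)-6-{[(tert-butyldiphenylsilyl)oxy]methyl}-8-[(tert-butyldimethylsilyl)oxy]-2-methylideneoct-5-en-1-ol | OCC(=C)CC/C=C(/CO[Si](c1ccccc1)(c1ccccc1)C(C)(C)C)CCO[Si](C)(C)C(C)(C)C | intermediate
29 | (5E)-6-{[(tert-butyldiphenylsilyl)oxy]methyl}-8-[(tert-butyldimethylsilyl)oxy]-2-methylideneoct-5-en-1-yl acetate | CC(=O)OCC(=C)CC/C=C(/CO[Si](c1ccccc1)(c1ccccc1)C(C)(C)C)CCO[Si](C)(C)C(C)(C)C | intermediate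
30 | (5E)-6-{[(tert-butyldiphenylsilyl)oxy]methyl}-8-hydroxy-2-methylideneoct-5-en-1-yl acetate | CC(=O)OCC(=C)CC/C=C(/CO[Si](c1ccccc1)(c1ccccc1)C(C)(C)C)CCO | intermediate
31 | (5E)-6-{[(tert-butyldiphenylsilyl)oxy]methyl}-2-methylidene-8-oxooct-5-en-1-yl acetate | CC(=O)OCC(=C)CC/C=C(/CO[Si](c1ccccc1)(c1ccccc1)C(C)(C)C)CC=O | intermediate
32 | {[(5R)-5-ethenyl-2-oxo-2,5-dihydrofuran-3-yl]methyl}zinc bromide | O=C1O[C@H](C=C)C=C1C[Zn]Br | intermediate
33 | (5E,8S)-6-{[(tert-butyldiphenylsilyl)oxy]methyl}-8-[(2R,3R)-2-ethenyl-4-methylidene-5-oxooxolan-3-yl]-8-hydroxy-2-methylideneoct-5-en-1-yl acetate | C=C1C(=O)O[C@H](C=C)[C@H]1[C@@H](O)C/C(=C\CCC(=C)COC(C)=O)CO[Si](c1ccccc1)(c1ccccc1)C(C)(C)C | intermediate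
34 | (2S)-2-methylbutanoic acid | CC[C@H](C)C(=O)O | starting material
35 | (1S,3E)-8-acetoxy-3-{[(tert-butyldiphenylsilyl)oxy]methyl}-1-[(2R,3R)-2-ethenyl-4-methylidene-5-oxooxolan-3-yl]-7-methylideneoct-3-en-1-yl (2S)-2-methylbutanoate | C=C1C(=O)O[C@H](C=C)[C@H]1[C@@H](OC(=O)[C@@H](C)CC)C/C(=C\CCC(=C)COC(C)=O)CO[Si](c1ccccc1)(c1ccccc1)C(C)(C)C | intermediate
36 | (1S,3E)-8-acetoxy-1-[(2R,3R)-2-ethenyl-4-methylidene-5-oxooxolan-3-yl]-3-(hydroxymethyl)-7-methylideneoct-3-en-1-yl (2S)-2-methylbutanoate | C=C1C(=O)O[C@H](C=C)[C@H]1[C@@H](OC(=O)[C@@H](C)CC)C/C(=C\CCC(=C)COC(C)=O)CO | intermediate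
37 | (1S,3E)-8-acetoxy-1-[(2R,3R)-2-ethenyl-4-methylidene-5-oxooxolan-3-yl]-3-formyl-7-methylideneoct-3-en-1-yl (2S)-2-methylbutanoate | C=C1C(=O)O[C@H](C=C)[C@H]1[C@@H](OC(=O)[C@@H](C)CC)C/C(=C\CCC(=C)COC(C)=O)C=O | intermediate
38 | [(3aR,4S,6E,10E,11aR)-10-(acetoxymethyl)-6-formyl-3-methylidene-2-oxo-2,3,3a,4,5,8,9,11a-octahydrocyclodeca[b]furan-4-yl] (2S)-2-methylbutanoate | C=C1C(=O)O[C@@H]2/C=C(/COC(C)=O)CC/C=C(/C=O)C[C@H](OC(=O)[C@@H](C)CC)[C@@H]12 | target

**Step count**

Total steps: 23. Longest linear sequence: 15 steps (steps 8–10 and 12–23). Fragment 1 (steps 1–7) and phosphonate 23 (step 11) are made in parallel.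

**The three steps most likely to fail**

1. Step 23 (ring-closing metathesis). The risks are a strained ten-membered ring, a sluggish 1,1-disubstituted partner and oligomerisation. The fallback closes the ring at C7–C8 by an intramolecular Barbier allylation after the fragments have been joined at C4=C5 by cross-metathesis; it sets out from 28 and 13 and comes back to the route at 38. MnO2 in CH2Cl2 oxidises 28 to the 2-substituted acrolein F1. Cross-metathesis of F1 with 13 (second-generation Hoveyda–Grubbs catalyst RuCl2(H2IMes)(=CH-C6H4-2-OiPr), CH2Cl2, 40 °C) gives the E-enal F2. Its formyl group is trans to C6, the thermodynamically preferred enal geometry, which is the ring-cis arrangement of C3 and C6. Reduction with NaBH4/CeCl3·7H2O in MeOH at −78 °C gives the allylic alcohol F3, Ac2O/pyridine gives the acetate F4, CSA/MeOH gives the primary alcohol F5, and Dess–Martin oxidation gives the bromo aldehyde F6. Zn dust in THF/aq NH4Cl at high dilution (CrCl2 in THF as the alternative metal) closes the ten-membered ring to the macrocyclic alcohol F7; the C8 configuration from this macrocyclic transition state would have to be checked. DCC/DMAP with 34 gives the ester F8, HF·pyridine gives the allylic alcohol F9, and Dess–Martin oxidation gives 38.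

2. Step 19 (Barbier allylation). The risks are the anti/syn ratio at C8, migration of the alkene of 31 into conjugation, and translactonisation of the hydroxy lactone. The fallback sets C8 by inversion instead of by the allylation transition state; it sets out from 31 and 13 and comes back at 35. The 8-epimeric alcohol F10, separated from the same allylation, is esterified with 34 under Mitsunobu conditions (PPh3, DIAD, toluene, 0 °C → rt); this inverts C8 and gives 35 directly, so both C8 epimers converge.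

3. Step 12 (Horner–Wadsworth–Emmons olefination). An α-branched phosphonate may give a poor E/Z ratio, and this alkene is the only stereo-element of fragment 2. The fallback builds the trisubstituted alkene by cross-metathesis with a 2-substituted acrolein, which gives the E-enal under thermodynamic control; it sets out from 19 and comes back at 26. Wittig methylenation of 19 (Ph3P=CH2, THF, 0 °C) gives the diene F11. Purchased 4-[(tert-butyldimethylsilyl)oxy]butanal is α-methylenated (aq CH2O, pyrrolidine and EtCO2H as catalysts, i-PrOH, 45 °C) to the acrolein F12. Cross-metathesis of F11 with F12 (second-generation Hoveyda–Grubbs catalyst RuCl2(H2IMes)(=CH-C6H4-2-OiPr), CH2Cl2, 40 °C) gives the E-enal F13, and NaBH4/CeCl3·7H2O reduction gives 26.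

**Further compounds**

F1 | step 23 | (5E)-6-{[(tert-butyldiphenylsilyl)oxy]methyl}-8-[(tert-butyldimethylsilyl)oxy]-2-methylideneoct-5-enal | O=CC(=C)CC/C=C(/CO[Si](c1ccccc1)(c1ccccc1)C(C)(C)C)CCO[Si](C)(C)C(C)(C)C
F2 | step 23 | cross-metathesis E-enal: (5R)-3-(bromomethyl)furan-2(5H)-one carrying at C5 the (1E,5E)-2-formyl-6-{[(tert-butyldiphenylsilyl)oxy]methyl}-8-[(tert-butyldimethylsilyl)oxy]octa-1,5-dien-1-yl chain | O=C1O[C@H](/C=C(/C=O)CC/C=C(/CO[Si](c2ccccc2)(c2ccccc2)C(C)(C)C)CCO[Si](C)(C)C(C)(C)C)C=C1CBr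
F3 | step 23 | allylic alcohol from F2 (CH2OH in place of the formyl group) | O=C1O[C@H](/C=C(/CO)CC/C=C(/CO[Si](c2ccccc2)(c2ccccc2)C(C)(C)C)CCO[Si](C)(C)C(C)(C)C)C=C1CBr
F4 | step 23 | acetate of F3 | O=C1O[C@H](/C=C(/COC(C)=O)CC/C=C(/CO[Si](c2ccccc2)(c2ccccc2)C(C)(C)C)CCO[Si](C)(C)C(C)(C)C)C=C1CBr
F5 | step 23 | primary alcohol from F4 (TBS ether removed) | O=C1O[C@H](/C=C(/COC(C)=O)CC/C=C(/CO[Si](c2ccccc2)(c2ccccc2)C(C)(C)C)CCO)C=C1CBr
F6 | step 23 | bromo aldehyde from F5 (C8 aldehyde) | O=C1O[C@H](/C=C(/COC(C)=O)CC/C=C(/CO[Si](c2ccccc2)(c2ccccc2)C(C)(C)C)CC=O)C=C1CBr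
F7 | step 23 | macrocyclic alcohol: 38 with a free C8 hydroxyl and a CH2OTBDPS group in place of the formyl group | C=C1C(=O)O[C@@H]2/C=C(/COC(C)=O)CC/C=C(/CO[Si](c3ccccc3)(c3ccccc3)C(C)(C)C)C[C@H](O)[C@@H]12
F8 | step 23 | (2S)-2-methylbutanoate of F7 | C=C1C(=O)O[C@@H]2/C=C(/COC(C)=O)CC/C=C(/CO[Si](c3ccccc3)(c3ccccc3)C(C)(C)C)C[C@H](OC(=O)[C@@H](C)CC)[C@@H]12
F9 | step 23 | macrocyclic allylic alcohol: 38 with CH2OH in place of the formyl group | C=C1C(=O)O[C@@H]2/C=C(/COC(C)=O)CC/C=C(/CO)C[C@H](OC(=O)[C@@H](C)CC)[C@@H]12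
F10 | step 19 | (5E,8R)-6-{[(tert-butyldiphenylsilyl)oxy]methyl}-8-[(2R,3R)-2-ethenyl-4-methylidene-5-oxooxolan-3-yl]-8-hydroxy-2-methylideneoct-5-en-1-yl acetate (C8 epimer of 33) | C=C1C(=O)O[C@H](C=C)[C@H]1[C@H](O)C/C(=C\CCC(=C)COC(C)=O)CO[Si](c1ccccc1)(c1ccccc1)C(C)(C)C
F11 | step 12 | 1-methoxy-4-{[(2-methylidenehex-5-en-1-yl)oxy]methyl}benzene | C=CCCC(=C)COCc1ccc(OC)cc1
F12 | step 12 | 2-{2-[(tert-butyldimethylsilyl)oxy]ethyl}prop-2-enal | C=C(C=O)CCO[Si](C)(C)C(C)(C)C
F13 | step 12 | (2E)-2-{2-[(tert-butyldimethylsilyl)oxy]ethyl}-6-{[(4-methoxybenzyl)oxy]methyl}hepta-2,6-dienal | O=C/C(CCO[Si](C)(C)C(C)(C)C)=C/CCC(=C)COCc1ccc(OC)cc1
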